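The route rests on breaking the C2–C3 bond of the dihydrofuran ring. The chain O3–C3–C2–C(=CH2) is a homoallylic alcohol, and its allylic carbon C2 already bears the ring oxygen O1. It therefore maps onto the γ-addition of an allylmetal whose γ-carbon carries O1 to the aryl aldehyde carbon C3. In one operation a chiral copper–boryl catalyst converts a 2-formylaryl allenyl ether into that allylcopper, closes the five-membered ring and sets C2 and C3 cis. It also leaves a vinylic boronate on which the formyl carbon is later built. The precursor is aldehyde 9, a 2-(allenyloxy)benzaldehyde carrying the (S)-1-acetoxyethyl group para to oxygen. Its allene is made before acetate or aldehyde can meet base.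

Key step: step 7

Stereochemical reading of the target: (2R,3R) with the C2 alkenyl group and the C3 acyloxy group cis, and (S) at the side-chain carbinol carbon.

Assumption: the sense of induction of a bisphosphine–copper catalyst on this tethered substrate cannot be predicted with certainty. (R)-DTBM-SEGPHOS is written for the Si-face addition, and its commercial (S)-antipode takes its place if a trial run shows the opposite sense.

Step 1
Reactants: 1 4'-hydroxyacetophenone
Product: 2 5-acetyl-2-hydroxybenzaldehyde
Conditions: hexamethylenetetramine (1.1 equiv), CF3CO2H, reflux; then aq HCl, rt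
Reagents that add atoms: hexamethylenetetramine C1N2CN3CN1CN(C2)C3; water O
Why: Duff formylation, in which iminium ions released from hexamethylenetetramine attack the ring ortho to the phenol (para is blocked by the acetyl group and both ortho positions are equivalent), and an internal hydride shift followed by hydrolysis of the benzylic imine gives the salicylaldehyde.

Step 2
Reactants: 2 5-acetyl-2-hydroxybenzaldehyde; 3 propargyl bromide
Product: 4 5-acetyl-2-(prop-2-yn-1-yloxy)benzaldehyde
Conditions: K2CO3, DMF, rt
Reagents that add atoms: propargyl bromide C#CCBr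
Why: Williamson ether synthesis, an SN2 displacement of a primary propargylic bromide by an acidic, doubly acceptor-substituted phenoxide, for which K2CO3 is base enough and leaves the enolisable ketone alone.

Step 3
Reactants: 4 5-acetyl-2-(prop-2-yn-1-yloxy)benzaldehyde
Product: 5 1-[3-(dimethoxymethyl)-4-(prop-2-yn-1-yloxy)phenyl]ethan-1-one
Conditions: HC(OMe)3 (1.5 equiv), p-TsOH·H2O (1 mol %), MeOH, 0 °C → rt; Et3N quench
Reagents that add atoms: trimethyl orthoformate COC(OC)OC
Why: Chemoselective acid-catalysed acetalisation, since the formyl group is far more electrophilic and less hindered than the aryl methyl ketone, which the para oxygen deactivates further, so a small excess of orthoformate should mask the aldehyde only.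

Step 4
Reactants: 5 1-[3-(dimethoxymethyl)-4-(prop-2-yn-1-yloxy)phenyl]ethan-1-one
Product: 6 (1S)-1-[3-(dimethoxymethyl)-4-(prop-2-yn-1-yloxy)phenyl]ethan-1-ol
Conditions: RuCl[(S,S)-TsDPEN](p-cymene) (1 mol %), HCO2Na (5 equiv), H2O–MeOH 1:1, 40 °C
Reagents that add atoms: none
Why: Noyori–Ikariya asymmetric transfer hydrogenation, in which the (S,S)-configured ruthenium hydride/amine delivers hydride to the Re face of the aryl methyl ketone through the outer-sphere six-membered transition state steered by the arene-ligand/aryl contact and so sets the (S)-carbinol, while formate makes the reduction irreversible for this electron-rich ketone, the near-neutral medium keeps the acetal intact and the remote alkyne is a spectator.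

Step 5
Reactants: 6 (1S)-1-[3-(dimethoxymethyl)-4-(prop-2-yn-1-yloxy)phenyl]ethan-1-ol
Product: 8 (1S)-1-[3-(dimethoxymethyl)-4-(propa-1,2-dien-1-yloxy)phenyl]ethyl acetate, via potassium alkoxide 7 (not isolated)
Conditions: t-BuOK (1.5 equiv), THF, 0 °C → rt; then Ac2O (3 equiv), 0 °C
Reagents that add atoms: acetic anhydride CC(=O)OC(C)=O
Why: Base-mediated propargyl-to-allenyl prototropic isomerisation of an aryl propargyl ether, placed here because the substrate offers t-BuOK only an acetal and an alkoxide (an acetate would be cleaved and a free aldehyde attacked), followed by O-acetylation of the alkoxide in the same flask, which does not touch the C–O bond of the (S)-centre.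

Step 6
Reactants: 8 (1S)-1-[3-(dimethoxymethyl)-4-(propa-1,2-dien-1-yloxy)phenyl]ethyl acetate
Product: 9 (1S)-1-[3-formyl-4-(propa-1,2-dien-1-yloxy)phenyl]ethyl acetate
Conditions: PPTS (10 mol %), acetone–H2O 20:1, 0 °C → rt; NaHCO3 quench
Reagents that add atoms: water O
Why: Acid-catalysed acetal hydrolysis, in which ionisation of the dimethyl acetal to an oxocarbenium ion stabilised by the ortho oxygen is much faster than C-protonation of an aryloxyallene whose oxygen lone pair is shared with the arene, so a pyridinium buffer in wet acetone should free the aldehyde without hydrating the allene or ionising the benzylic acetate.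

Step 7
Reactants: 9 (1S)-1-[3-formyl-4-(propa-1,2-dien-1-yloxy)phenyl]ethyl acetate; 10 bis(pinacolato)diboron
Product: 13 (1S)-1-{(2R,3R)-3-hydroxy-2-[1-(4,4,5,5-tetramethyl-1,3,2-dioxaborolan-2-yl)ethenyl]-2,3-dihydro-1-benzofuran-5-yl}ethyl acetate (C2/C3 cis), via Z-allylcopper 11 (not isolated), via O3-boryl ether 12 (not isolated)
Conditions: CuCl (5 mol %), (R)-DTBM-SEGPHOS (6 mol %), NaOt-Bu (10 mol %), B2pin2 (1.1 equiv), THF, 0 °C → rt; then aq NH4Cl
Reagents that add atoms: bis(pinacolato)diboron CC1(C)OB(OC1(C)C)B1OC(C)(C)C(C)(C)O1
Why: The monovalent copper alkoxide CuOt-Bu, made from CuCl and NaOt-Bu, exchanges with B2pin2, and the ligated Cu–Bpin inserts the unhindered terminal C=C of the allenyl ether from the side remote from the aryloxy group, with boron going to the central carbon and copper to CH2, which gives the (Z)-γ-aryloxyallylcopper 11. This species adds through its γ-carbon to the neighbouring formyl group in a cyclic chair-like array held together by coordination of the aldehyde oxygen to copper, after which B2pin2 borylates the copper alkoxide to give 12 and returns Cu–Bpin. The closest known reaction type is the copper-catalysed three-component borylative coupling of allenes with aldehydes or ketones together with its ring-forming variant on tethered ketones, and γ-oxyallylcopper species are also known from reductive couplings of alkoxyallenes. The dihydrofuran ring closes in a 5-exo-trig mode at the carbonyl carbon, whereas α-attack would require a seven-membered ring. The cis relation of C2 and C3 follows from the Z geometry, which puts O1 axial and the tethered aryl group equatorial in the chair, while the chiral bisphosphine selects the Si face of the aldehyde (3R, hence 2R) and the remote (S)-centre only turns any facial leakage into a diastereomer. The step needs allene insertion to outrun direct borylation of the aldehyde and a second borylcupration of the product, which the electron-rich terminal allene, the intramolecular trap and the near-stoichiometric charge of B2pin2 should secure.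

Step 8
Reactants: 13 cis-hydroxy alkenylboronate; 14 isovaleryl chloride
Product: 15 (2R,3R)-5-[(1S)-1-acetoxyethyl]-2-[1-(4,4,5,5-tetramethyl-1,3,2-dioxaborolan-2-yl)ethenyl]-2,3-dihydro-1-benzofuran-3-yl 3-methylbutanoate
Conditions: isovaleryl chloride (1.5 equiv), pyridine (3 equiv), DMAP (10 mol %), CH2Cl2, 0 °C
Reagents that add atoms: isovaleryl chloride CC(C)CC(=O)Cl
Why: DMAP-catalysed O-acylation of a secondary benzylic alcohol with an acid chloride, which leaves the C3–O bond and therefore the (3R) configuration untouched, removes the hydroxyl group that could bind to boron in the next step, and is run cold to avoid loss of the ester with aromatisation to the benzofuran.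

Step 9
Reactants: 15 isovalerate alkenylboronate
Product: 18 (2R,3R)-5-[(1S)-1-acetoxyethyl]-2-(3-hydroxyprop-1-en-2-yl)-2,3-dihydro-1-benzofuran-3-yl 3-methylbutanoate, via chloromethyl ate complex 16 (not isolated), via allylboronate 17 (not isolated)
Conditions: ICH2Cl (1.3 equiv), n-BuLi (1.2 equiv, added last, dropwise), THF, −78 °C → rt; then NaBO3·4H2O, THF–H2O, rt
Reagents that add atoms: chloroiodomethane ClCI; sodium perborate tetrahydrate O[B-]1(O)OO[B-](O)(O)OO1.[Na+].[Na+]
Why: Matteson homologation followed by boronate oxidation, in which LiCH2Cl generated by fast iodine–lithium exchange in the presence of 15 is captured by the Lewis-acidic boron faster than it adds to an ester, the alkenyl group of 16 migrates from boron to carbon with loss of chloride on warming, and perborate, mild enough for acetates, turns the C–B bond of 17 into C–OH without touching C2 or C3.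

Step 10
Reactants: 18 2-substituted allyl alcohol
Product: 19 (2R,3R)-5-[(1S)-1-acetoxyethyl]-2-(3-oxoprop-1-en-2-yl)-2,3-dihydro-1-benzofuran-3-yl 3-methylbutanoate (CNP0252902.1)
Conditions: activated MnO2 (15 equiv), CH2Cl2, rt
Reagents that add atoms: none
Why: Allylic alcohol oxidation with activated MnO2, a neutral heterogeneous oxidant that stops at the enal, spares both esters and supplies no base that could trigger loss of isovalerate from C3 and aromatisation.

Compound list
1 | 4'-hydroxyacetophenone | CC(=O)c1ccc(O)cc1 | starting material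
2 | 5-acetyl-2-hydroxybenzaldehyde | CC(=O)c1ccc(O)c(C=O)c1 | intermediate
3 | propargyl bromide | C#CCBr | starting material
4 | 5-acetyl-2-(prop-2-yn-1-yloxy)benzaldehyde | CC(=O)c1ccc(OCC#C)c(C=O)c1 | intermediate
5 | 1-[3-(dimethoxymethyl)-4-(prop-2-yn-1-yloxy)phenyl]ethan-1-one | CC(=O)c1ccc(OCC#C)c(C(OC)OC)c1 | intermediate
6 | (1S)-1-[3-(dimethoxymethyl)-4-(prop-2-yn-1-yloxy)phenyl]ethan-1-ol | C#CCOc1ccc([C@H](C)O)cc1C(OC)OC | intermediate
7 | potassium (1S)-1-[3-(dimethoxymethyl)-4-(propa-1,2-dien-1-yloxy)phenyl]ethan-1-olate | C=C=COc1ccc([C@H](C)[O-])cc1C(OC)OC.[K+] | intermediate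
8 | (1S)-1-[3-(dimethoxymethyl)-4-(propa-1,2-dien-1-yloxy)phenyl]ethyl acetate | C=C=COc1ccc([C@H](C)OC(C)=O)cc1C(OC)OC | intermediate
9 | (1S)-1-[3-formyl-4-(propa-1,2-dien-1-yloxy)phenyl]ethyl acetate | C=C=COc1ccc([C@H](C)OC(C)=O)cc1C=O | intermediate
10 | bis(pinacolato)diboron | CC1(C)OB(OC1(C)C)B1OC(C)(C)C(C)(C)O1 | starting material
11 | (Z)-3-aryloxy-2-(pinacolatoboryl)allylcopper derived from 9 (bisphosphine on copper omitted) | [Cu]C/C(B1OC(C)(C)C(C)(C)O1)=C\Oc1ccc([C@H](C)OC(C)=O)cc1C=O | intermediate
12 | O3-(pinacolatoboryl) ether of 13, (2R,3R,1'S) | C=C(B3OC(C)(C)C(C)(C)O3)[C@H]1Oc2ccc([C@H](C)OC(C)=O)cc2[C@H]1OB4OC(C)(C)C(C)(C)O4 | intermediate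
13 | (1S)-1-{(2R,3R)-3-hydroxy-2-[1-(pinacolatoboryl)ethenyl]-2,3-dihydro-1-benzofuran-5-yl}ethyl acetate, cis | C=C(B3OC(C)(C)C(C)(C)O3)[C@H]1Oc2ccc([C@H](C)OC(C)=O)cc2[C@H]1O | intermediate
14 | isovaleryl chloride | CC(C)CC(=O)Cl | starting material
15 | (2R,3R)-5-[(1S)-1-acetoxyethyl]-2-[1-(pinacolatoboryl)ethenyl]-2,3-dihydro-1-benzofuran-3-yl 3-methylbutanoate | C=C(B3OC(C)(C)C(C)(C)O3)[C@H]1Oc2ccc([C@H](C)OC(C)=O)cc2[C@H]1OC(=O)CC(C)C | intermediate
16 | lithium (chloromethyl)boronate ate complex of 15 | C=C([B-]3(CCl)OC(C)(C)C(C)(C)O3)[C@H]1Oc2ccc([C@H](C)OC(C)=O)cc2[C@H]1OC(=O)CC(C)C.[Li+] | intermediate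
17 | (2R,3R)-5-[(1S)-1-acetoxyethyl]-2-[3-(pinacolatoboryl)prop-1-en-2-yl]-2,3-dihydro-1-benzofuran-3-yl 3-methylbutanoate | C=C(CB3OC(C)(C)C(C)(C)O3)[C@H]1Oc2ccc([C@H](C)OC(C)=O)cc2[C@H]1OC(=O)CC(C)C | intermediate
18 | (2R,3R)-5-[(1S)-1-acetoxyethyl]-2-(3-hydroxyprop-1-en-2-yl)-2,3-dihydro-1-benzofuran-3-yl 3-methylbutanoate | C=C(CO)[C@H]1Oc2ccc([C@H](C)OC(C)=O)cc2[C@H]1OC(=O)CC(C)C | intermediate
19 | (2R,3R)-5-[(1S)-1-acetoxyethyl]-2-(3-oxoprop-1-en-2-yl)-2,3-dihydro-1-benzofuran-3-yl 3-methylbutanoate | C=C(C=O)[C@H]1Oc2ccc([C@H](C)OC(C)=O)cc2[C@H]1OC(=O)CC(C)C | target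

Total step count: 10. Longest linear sequence: 10 steps, from 1 to 19.

Steps most likely to fail

1. Step 7. The ligand may discriminate the two aldehyde faces poorly. The chiral catalyst may also be too slow, so that direct borylation of the formyl group competes with allene insertion.
   - The fallback moves absolute stereocontrol from the C–C bond formation to the acylation. It sets out from 9.
   - The cyclisation is run with an achiral, more active catalyst (CuCl, Xantphos, NaOt-Bu, B2pin2, THF, same work-up). Only the cis preference of the cyclic transition state is then required.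
   - This should give 13 together with its ring-epimeric (2S,3S) cis diastereomer F1.
   - The mixture then undergoes acylative kinetic resolution, a known method for secondary benzylic alcohols. The conditions are (S)-benzotetramisole, chosen by the aryl-stacking model, with isovaleric anhydride and i-Pr2NEt in CHCl3 at 0 °C.
   - Alcohol 13 is esterified while F1 stays an alcohol, so chromatography delivers 15, where the route is rejoined. The cost is half of the material.

2. Step 9. The carbenoid, or n-BuLi before exchange, may attack the acetate or isovalerate carbonyl in competition with formation of the boron ate complex.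
   - The fallback avoids organolithium reagents altogether and sets out from 15.
   - Ipso-iododeboronation with NaI and chloramine-T in aqueous THF gives the alkenyl iodide F2.
   - Stille coupling of F2 with (tributylstannyl)methanol under Pd(PPh3)4 (zerovalent palladium) in dioxane at 80 °C installs the CH2OH group directly.
   - The route is rejoined at 18.

3. Step 6. Acid-promoted hydration of the allenyl ether, with loss of the three-carbon unit, may compete with acetal cleavage.
   - The fallback keeps the aldehyde carbon at the alcohol level, so no acid is needed once the allene exists. It sets out from 4.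
   - Transfer hydrogenation with RuCl[(S,S)-TsDPEN](p-cymene) in HCO2H–Et3N reduces both carbonyl groups to the (S)-diol F3.
   - TBSCl and imidazole at 0 °C silylate the primary hydroxyl group selectively to give the silyl ether F4.
   - t-BuOK in THF gives the allenyl ether alcohol F5. The masked ortho oxygen cannot add to the allene.
   - Ac2O, pyridine and DMAP give the acetate F6.
   - TBAF buffered with AcOH gives the benzylic alcohol F7.
   - MnO2 in CH2Cl2 oxidises F7 to 9, where the route is rejoined.

Further compounds
F1 | step 7 | (1S)-1-{(2S,3S)-3-hydroxy-2-[1-(pinacolatoboryl)ethenyl]-2,3-dihydro-1-benzofuran-5-yl}ethyl acetate, cis | C=C(B3OC(C)(C)C(C)(C)O3)[C@@H]1Oc2ccc([C@H](C)OC(C)=O)cc2[C@@H]1O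
F2 | step 9 | (2S,3R)-5-[(1S)-1-acetoxyethyl]-2-(1-iodoethenyl)-2,3-dihydro-1-benzofuran-3-yl 3-methylbutanoate (same spatial arrangement as 15; the C2 descriptor changes because iodine raises the rank of the alkenyl carbon) | C=C(I)[C@H]1Oc2ccc([C@H](C)OC(C)=O)cc2[C@H]1OC(=O)CC(C)C
F3 | step 6 | (1S)-1-[3-(hydroxymethyl)-4-(prop-2-yn-1-yloxy)phenyl]ethan-1-ol | C#CCOc1ccc([C@H](C)O)cc1CO
F4 | step 6 | (1S)-1-[3-{[(tert-butyldimethylsilyl)oxy]methyl}-4-(prop-2-yn-1-yloxy)phenyl]ethan-1-ol | C#CCOc1ccc([C@H](C)O)cc1CO[Si](C)(C)C(C)(C)C
F5 | step 6 | (1S)-1-[3-{[(tert-butyldimethylsilyl)oxy]methyl}-4-(propa-1,2-dien-1-yloxy)phenyl]ethan-1-ol | C=C=COc1ccc([C@H](C)O)cc1CO[Si](C)(C)C(C)(C)C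
F6 | step 6 | (1S)-1-[3-{[(tert-butyldimethylsilyl)oxy]methyl}-4-(propa-1,2-dien-1-yloxy)phenyl]ethyl acetate | C=C=COc1ccc([C@H](C)OC(C)=O)cc1CO[Si](C)(C)C(C)(C)C
F7 | step 6 | (1S)-1-[3-(hydroxymethyl)-4-(propa-1,2-dien-1-yloxy)phenyl]ethyl acetate | C=C=COc1ccc([C@H](C)OC(C)=O)cc1CO
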